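**Retrosynthetic overview**

1. Feature: the carbocycle C1–C6 is a masked 6-acyloxy-2-methylcyclohex-2-enone. Its C1 carbonyl and C3 are 1,5-related through C6 and C5, so the ring divides into an α-acyloxy β-keto ester (C2, C1, C6 with the C2 methyl and the isovalerate) and an enal (C3–C5) that carries C7 as a ketal-masked acetyl group.
2. Key disconnection: C6–C5 (Michael addition) and C2=C3 (aldol condensation, ring closure) with loss of the tert-butyl ester; this closes the only carbocycle and sets C5 and C6.
3. Ring oxirane C2–C3: C1 ketone → β-alcohol → hydroxyl-directed epoxidation; C1 is reoxidised in the last step.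
4. Side chain: acetyl → enol triflate → C7(=C14H2)–C8H2OH; a Sharpless epoxidation closes the C7/C14 oxirane under reagent control; C8–C9 is made by adding a C9–C11 alkenylzinc to the C8 aldehyde.
5. Order of ring formation: cyclohexene (step 5), C2/C3 oxirane (step 7), C7/C14 oxirane (step 12); then desilylation and oxidation of the C1 and C8 carbinols.

Key step: step 5

Remark: locants are terpenoid-type (ring C1 ketone, C2 methyl-bearing oxirane carbon, C3, C4, C5 side-chain carbon, C6 ester carbon; chain C7, its oxirane CH2 C14, C8–C11); β is the ring face that carries the C5 side chain; compounds 5 and 19 and (tributylstannyl)methanol are taken to be purchasable.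

**Route**

Step 1
Reactants: 1 2-methyl-2-vinyl-1,3-dioxolane
Product: 2 2-methyl-1,3-dioxolane-2-carbaldehyde
Conditions: O3, CH2Cl2, −78 °C; then Me2S, −78 °C → rt; crude solution used directly
Reagents that add atoms: ozone, [O-][O+]=O
Why: Ozonolysis with reductive work-up cleaves the terminal vinyl group to the aldehyde, and the ketal is inert to ozone.

Step 2
Reactants: 2 2-methyl-1,3-dioxolane-2-carbaldehyde; 3 (triphenylphosphoranylidene)acetaldehyde
Product: 4 (E)-3-(2-methyl-1,3-dioxolan-2-yl)prop-2-enal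
Conditions: CH2Cl2, rt → 40 °C
Reagents that add atoms: none
Why: Wittig olefination with the stabilised formylmethylene ylide should give the E-enal, and the electron-poor α,α-dioxygenated aldehyde 2 reacts faster than the conjugated product, which limits a second homologation.

Step 3
Reactants: 5 tert-butyl 3-oxopentanoate
Product: 6 tert-butyl 2-diazo-3-oxopentanoate
Conditions: 4-acetamidobenzenesulfonyl azide, Et3N, MeCN, 0 °C → rt
Reagents that add atoms: 4-acetamidobenzenesulfonyl azide, CC(=O)Nc1ccc(cc1)S(=O)(=O)N=[N+]=[N-]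
Why: Regitz diazo transfer to the doubly activated methylene of a β-keto ester is a standard, dependable reaction.

Step 4
Reactants: 6 tert-butyl 2-diazo-3-oxopentanoate; 7 3-methylbutanoic acid
Product: 8 tert-butyl 2-(3-methylbutanoyloxy)-3-oxopentanoate (racemic)
Conditions: Rh2(OAc)4 (1 mol%), 7 (2 equiv), 1,2-dichloroethane, 60 °C
Reagents that add atoms: none
Why: The rhodium carbenoid formed from the diazo keto ester inserts into the O–H bond of the carboxylic acid (carbenoid O–H insertion), which places the isovalerate on the future C6 before the ring exists.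

Step 5
Reactants: 4 (E)-3-(2-methyl-1,3-dioxolan-2-yl)prop-2-enal; 8 tert-butyl 2-(3-methylbutanoyloxy)-3-oxopentanoate
Product: 10 (5R,6S)-2-methyl-5-(2-methyl-1,3-dioxolan-2-yl)-6-(3-methylbutanoyloxy)cyclohex-2-en-1-one, via Michael adduct 9 (not isolated)
Conditions: (S)-2-[bis(3,5-bis(trifluoromethyl)phenyl)(trimethylsilyloxy)methyl]pyrrolidine (20 mol%), PhCO2H (20 mol%), PhMe, rt; then TsOH (anhydrous, 0.3 equiv), PhMe, 80 °C, Dean–Stark trap charged with 4 Å sieves
Reagents that add atoms: none
Why: Proposed new method: the (S)-amine condenses with enal 4 to an E-iminium ion with one face blocked by the diaryl(silyloxy)methyl group, the enol of 8 adds through its acyloxy-bearing carbon to the β-carbon (new C6–C5 bond) and hydrolysis releases aldehyde 9, after which TsOH removes the tert-butyl group as isobutene, the β-keto acid loses CO2 and the enol of the ethyl ketone (C2) condenses with the aldehyde (C3) to the C2=C3 enone. The closest known reaction is the diarylprolinol silyl ether Michael addition of α-unsubstituted tert-butyl β-keto esters to enals followed by acid-mediated aldol condensation and decarboxylation to 5-substituted cyclohex-2-enones; what has not been shown is a donor that carries an α-acyloxy group and so passes through a fully substituted C6. The six-membered ring closes by a 6-(enolexo)-exo-trig aldol, the only feasible closure because attack from C6 would require a four-membered ring. C5 is fixed by the catalyst, since approach to the unshielded face of the iminium ion from the (S)-amine corresponds to 5R here, and C6 is set under thermodynamic control, because the enol left by decarboxylation is protonated and the α-acyloxy ketone equilibrates in the acid to the trans-diequatorial isomer. The step needs 1,4- and not 1,2-addition, which iminium activation provides, C- and not O-alkylation of the donor, which the soft iminium acceptor favours, and survival of the dioxolane and the isovalerate, which is secured by keeping the acid stage anhydrous through azeotropic removal of the water of condensation.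

Step 6
Reactants: 10 (5R,6S)-2-methyl-5-(2-methyl-1,3-dioxolan-2-yl)-6-(3-methylbutanoyloxy)cyclohex-2-en-1-one
Product: 11 (1S,5R,6S)-2-methyl-5-(2-methyl-1,3-dioxolan-2-yl)-6-(3-methylbutanoyloxy)cyclohex-2-en-1-ol (C1-OH β)
Conditions: NaBH4, CeCl3·7H2O, MeOH, −78 °C
Reagents that add atoms: none
Why: Luche 1,2-reduction in which hydride adds axially to the half-chair carrying the C5 and C6 groups equatorially (the course known for carvone to cis-carveol) should set C1 with the hydroxyl β, cis to the C5 side chain and trans to the ester, and the low temperature suppresses acyl migration.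

Step 7
Reactants: 11 (1S,5R,6S)-2-methyl-5-(2-methyl-1,3-dioxolan-2-yl)-6-(3-methylbutanoyloxy)cyclohex-2-en-1-ol
Product: 12 2β,3β-epoxy-1β-hydroxy-2-methyl-5β-(2-methyl-1,3-dioxolan-2-yl)cyclohexan-6α-yl 3-methylbutanoate
Conditions: VO(acac)2 (5 mol%), t-BuOOH (decane), CH2Cl2, 0 °C → rt
Reagents that add atoms: tert-butyl hydroperoxide, CC(C)(C)OO
Why: Hydroxyl-directed vanadium-catalysed epoxidation delivers oxygen to the alkene face syn to the C1 hydroxyl, so C2 and C3 are set with the oxirane β as in the target.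

Step 8
Reactants: 12 2β,3β-epoxy-1β-hydroxy-2-methyl-5β-(2-methyl-1,3-dioxolan-2-yl)cyclohexan-6α-yl 3-methylbutanoate
Product: 13 1β-(tert-butyldimethylsilyloxy)-2β,3β-epoxy-2-methyl-5β-(2-methyl-1,3-dioxolan-2-yl)cyclohexan-6α-yl 3-methylbutanoate
Conditions: TBSOTf, 2,6-lutidine, CH2Cl2, −78 °C
Reagents that add atoms: tert-butyldimethylsilyl trifluoromethanesulfonate, CC(C)(C)[Si](C)(C)OS(=O)(=O)C(F)(F)F
Why: Silylation with the silyl triflate and a hindered base protects the hindered C1 hydroxyl at low temperature before ketal or oxirane can be activated, and it blocks acyl migration from C6 in the later basic steps.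

Step 9
Reactants: 13 1β-(tert-butyldimethylsilyloxy)-2β,3β-epoxy-2-methyl-5β-(2-methyl-1,3-dioxolan-2-yl)cyclohexan-6α-yl 3-methylbutanoate
Product: 14 5β-acetyl-1β-(tert-butyldimethylsilyloxy)-2β,3β-epoxy-2-methylcyclohexan-6α-yl 3-methylbutanoate
Conditions: PPTS (0.3 equiv), acetone/H2O 9:1, 45 °C
Reagents that add atoms: water, O
Why: Mild acid hydrolysis of the ketal, in which a ketone dioxolane should be cleaved by pyridinium tosylate much faster than the TBS ether or the oxirane, the latter being deactivated by the neighbouring siloxy group.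

Step 10
Reactants: 14 5β-acetyl-1β-(tert-butyldimethylsilyloxy)-2β,3β-epoxy-2-methylcyclohexan-6α-yl 3-methylbutanoate
Product: 15 1β-(tert-butyldimethylsilyloxy)-2β,3β-epoxy-2-methyl-5β-[1-(trifluoromethylsulfonyloxy)ethenyl]cyclohexan-6α-yl 3-methylbutanoate
Conditions: KN(SiMe3)2, THF, −78 °C; then PhNTf2, −78 → −40 °C
Reagents that add atoms: N-phenylbis(trifluoromethanesulfonimide), O=S(=O)(N(c1ccccc1)S(=O)(=O)C(F)(F)F)C(F)(F)F
Why: Kinetic deprotonation of the methyl ketone by the hindered amide base occurs at the methyl group and O-triflation of that enolate gives the terminal enol triflate, while the equatorial C6 ester is not aligned for β-elimination should some C5 enolate form.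

Step 11
Reactants: 15 1β-(tert-butyldimethylsilyloxy)-2β,3β-epoxy-2-methyl-5β-[1-(trifluoromethylsulfonyloxy)ethenyl]cyclohexan-6α-yl 3-methylbutanoate
Product: 16 1β-(tert-butyldimethylsilyloxy)-2β,3β-epoxy-5β-(3-hydroxyprop-1-en-2-yl)-2-methylcyclohexan-6α-yl 3-methylbutanoate
Conditions: Bu3SnCH2OH, Pd(PPh3)4 (5 mol%), LiCl, 1,4-dioxane, 90 °C
Reagents that add atoms: (tributylstannyl)methanol, OC[Sn](CCCC)(CCCC)CCCC
Why: Stille coupling of the enol triflate with the hydroxymethyl stannane forms the C7–C8 bond under neutral conditions and gives the 2-substituted allylic alcohol that the next step requires.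

Step 12
Reactants: 16 1β-(tert-butyldimethylsilyloxy)-2β,3β-epoxy-5β-(3-hydroxyprop-1-en-2-yl)-2-methylcyclohexan-6α-yl 3-methylbutanoate
Product: 17 1β-(tert-butyldimethylsilyloxy)-2β,3β-epoxy-5β-[2-(hydroxymethyl)oxiran-2-yl]-2-methylcyclohexan-6α-yl 3-methylbutanoate (C7 arranged as in the target; formally 7S here because C14 outranks C8)
Conditions: Ti(OiPr)4, L-(+)-diethyl tartrate, t-BuOOH, 4 Å sieves, CH2Cl2, −20 °C
Reagents that add atoms: tert-butyl hydroperoxide, CC(C)(C)OO
Why: Sharpless asymmetric epoxidation of the primary 2-substituted allylic alcohol, in which the tartrate and not the ring decides the face of C7=C14, and the L-(+)-ester, which gives (2S)-epoxy alcohols from 2-substituted allylic alcohols, corresponds to the target arrangement at C7.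

Step 13
Reactants: 17 1β-(tert-butyldimethylsilyloxy)-2β,3β-epoxy-5β-[2-(hydroxymethyl)oxiran-2-yl]-2-methylcyclohexan-6α-yl 3-methylbutanoate
Product: 18 1β-(tert-butyldimethylsilyloxy)-2β,3β-epoxy-5β-[(2R)-2-formyloxiran-2-yl]-2-methylcyclohexan-6α-yl 3-methylbutanoate
Conditions: Dess–Martin periodinane, NaHCO3, CH2Cl2, 0 °C → rt
Reagents that add atoms: none
Why: Buffered periodinane oxidation should give the non-enolisable α,β-epoxy aldehyde without touching the oxiranes, the ester or the silyl ether.

Step 14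
Reactants: 18 1β-(tert-butyldimethylsilyloxy)-2β,3β-epoxy-5β-[(2R)-2-formyloxiran-2-yl]-2-methylcyclohexan-6α-yl 3-methylbutanoate; 19 2-methyl-2-(trimethylsilyloxy)but-3-yne
Product: 22 1β-(tert-butyldimethylsilyloxy)-2β,3β-epoxy-5β-[(2R)-2-[(E)-1-hydroxy-4-methyl-4-(trimethylsilyloxy)pent-2-enyl]oxiran-2-yl]-2-methylcyclohexan-6α-yl 3-methylbutanoate (both C8 epimers), via alkenylzirconocene chloride 20 (not isolated), via alkenyl(methyl)zinc 21 (not isolated)
Conditions: 19, Cp2Zr(H)Cl, CH2Cl2, rt; Me2Zn, −65 °C; then 18, 0 °C; aq. NH4Cl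
Reagents that add atoms: none
Why: Syn-hydrozirconation of the terminal alkyne places zirconium on the terminal carbon with E geometry, and transmetalation to zinc gives an alkenylzinc that adds to the aldehyde but not to the ester or the oxiranes (hydrozirconation–transmetalation–carbonyl addition), forming C8–C9; both C8 epimers serve because C8 becomes a ketone.

Step 15
Reactants: 22 1β-(tert-butyldimethylsilyloxy)-2β,3β-epoxy-5β-[(2R)-2-[(E)-1-hydroxy-4-methyl-4-(trimethylsilyloxy)pent-2-enyl]oxiran-2-yl]-2-methylcyclohexan-6α-yl 3-methylbutanoate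
Product: 23 5β-[(2R)-2-[(E)-1,4-dihydroxy-4-methylpent-2-enyl]oxiran-2-yl]-2β,3β-epoxy-1β-hydroxy-2-methylcyclohexan-6α-yl 3-methylbutanoate (both C8 epimers)
Conditions: HF·pyridine, pyridine, THF, 0 °C → rt
Reagents that add atoms: none
Why: Buffered fluoride desilylation removes both silyl ethers under non-basic conditions, so the C6 ester should not migrate to the freed C1 hydroxyl and the oxiranes stay closed.

Step 16
Reactants: 23 5β-[(2R)-2-[(E)-1,4-dihydroxy-4-methylpent-2-enyl]oxiran-2-yl]-2β,3β-epoxy-1β-hydroxy-2-methylcyclohexan-6α-yl 3-methylbutanoate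
Product: 24 CNP0292003.1, the target
Conditions: Dess–Martin periodinane (3 equiv), NaHCO3, CH2Cl2, 0 °C → rt
Reagents that add atoms: none
Why: The periodinane oxidises the two secondary carbinols (C1 and the allylic C8) to ketones and cannot oxidise the tertiary C11 hydroxyl, and the buffered neutral medium avoids epimerisation at C6, whose trans arrangement is also the thermodynamically preferred one.

**Compound list**

1 | 2-methyl-2-vinyl-1,3-dioxolane | C=CC1(C)OCCO1 | starting material
2 | 2-methyl-1,3-dioxolane-2-carbaldehyde | O=CC1(C)OCCO1 | intermediate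
3 | (triphenylphosphoranylidene)acetaldehyde | O=CC=P(c1ccccc1)(c1ccccc1)c1ccccc1 | starting material
4 | (E)-3-(2-methyl-1,3-dioxolan-2-yl)prop-2-enal | O=C/C=C/C1(C)OCCO1 | intermediate
5 | tert-butyl 3-oxopentanoate | CCC(=O)CC(=O)OC(C)(C)C | starting material
6 | tert-butyl 2-diazo-3-oxopentanoate | CCC(=O)C(=[N+]=[N-])C(=O)OC(C)(C)C | intermediate
7 | 3-methylbutanoic acid | CC(C)CC(=O)O | starting material
8 | tert-butyl 2-(3-methylbutanoyloxy)-3-oxopentanoate (racemic) | CCC(=O)C(OC(=O)CC(C)C)C(=O)OC(C)(C)C | intermediate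
9 | tert-butyl (3R)-2-(3-methylbutanoyloxy)-3-(2-methyl-1,3-dioxolan-2-yl)-5-oxo-2-propanoylpentanoate (both C2 epimers; Michael adduct) | CCC(=O)C(OC(=O)CC(C)C)(C(=O)OC(C)(C)C)[C@@H](CC=O)C1(C)OCCO1 | intermediate
10 | (5R,6S)-2-methyl-5-(2-methyl-1,3-dioxolan-2-yl)-6-(3-methylbutanoyloxy)cyclohex-2-en-1-one | CC(C)CC(=O)O[C@@H]1C(=O)C(C)=CC[C@H]1C1(C)OCCO1 | intermediate
11 | (1S,5R,6S)-2-methyl-5-(2-methyl-1,3-dioxolan-2-yl)-6-(3-methylbutanoyloxy)cyclohex-2-en-1-ol | CC(C)CC(=O)O[C@@H]1[C@@H](O)C(C)=CC[C@H]1C1(C)OCCO1 | intermediate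
12 | 2β,3β-epoxy-1β-hydroxy-2-methyl-5β-(2-methyl-1,3-dioxolan-2-yl)cyclohexan-6α-yl 3-methylbutanoate | CC(C)CC(=O)O[C@@H]1[C@@H](O)[C@@]2(C)O[C@H]2C[C@H]1C1(C)OCCO1 | intermediate
13 | 1β-(tert-butyldimethylsilyloxy)-2β,3β-epoxy-2-methyl-5β-(2-methyl-1,3-dioxolan-2-yl)cyclohexan-6α-yl 3-methylbutanoate | CC(C)CC(=O)O[C@@H]1[C@@H](O[Si](C)(C)C(C)(C)C)[C@@]2(C)O[C@H]2C[C@H]1C1(C)OCCO1 | intermediate
14 | 5β-acetyl-1β-(tert-butyldimethylsilyloxy)-2β,3β-epoxy-2-methylcyclohexan-6α-yl 3-methylbutanoate | CC(C)CC(=O)O[C@@H]1[C@@H](O[Si](C)(C)C(C)(C)C)[C@@]2(C)O[C@H]2C[C@H]1C(C)=O | intermediate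
15 | 1β-(tert-butyldimethylsilyloxy)-2β,3β-epoxy-2-methyl-5β-[1-(trifluoromethylsulfonyloxy)ethenyl]cyclohexan-6α-yl 3-methylbutanoate | CC(C)CC(=O)O[C@@H]1[C@@H](O[Si](C)(C)C(C)(C)C)[C@@]2(C)O[C@H]2C[C@H]1C(=C)OS(=O)(=O)C(F)(F)F | intermediate
16 | 1β-(tert-butyldimethylsilyloxy)-2β,3β-epoxy-5β-(3-hydroxyprop-1-en-2-yl)-2-methylcyclohexan-6α-yl 3-methylbutanoate | CC(C)CC(=O)O[C@@H]1[C@@H](O[Si](C)(C)C(C)(C)C)[C@@]2(C)O[C@H]2C[C@H]1C(=C)CO | intermediate
17 | 1β-(tert-butyldimethylsilyloxy)-2β,3β-epoxy-5β-[2-(hydroxymethyl)oxiran-2-yl]-2-methylcyclohexan-6α-yl 3-methylbutanoate (C7 as in the target) | CC(C)CC(=O)O[C@@H]1[C@@H](O[Si](C)(C)C(C)(C)C)[C@@]2(C)O[C@H]2C[C@H]1[C@]1(CO)CO1 | intermediate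
18 | 1β-(tert-butyldimethylsilyloxy)-2β,3β-epoxy-5β-[(2R)-2-formyloxiran-2-yl]-2-methylcyclohexan-6α-yl 3-methylbutanoate | CC(C)CC(=O)O[C@@H]1[C@@H](O[Si](C)(C)C(C)(C)C)[C@@]2(C)O[C@H]2C[C@H]1[C@]1(C=O)CO1 | intermediate
19 | 2-methyl-2-(trimethylsilyloxy)but-3-yne | C#CC(C)(C)O[Si](C)(C)C | starting material
20 | (E)-[3-methyl-3-(trimethylsilyloxy)but-1-enyl]zirconocene chloride (cyclopentadienyl rings η5, drawn η1) | C[Si](C)(C)OC(C)(C)/C=C/[Zr](Cl)(C1C=CC=C1)C1C=CC=C1 | intermediate
21 | (E)-[3-methyl-3-(trimethylsilyloxy)but-1-enyl](methyl)zinc | C[Zn]/C=C/C(C)(C)O[Si](C)(C)C | intermediate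
22 | 1β-(tert-butyldimethylsilyloxy)-2β,3β-epoxy-5β-[(2R)-2-[(E)-1-hydroxy-4-methyl-4-(trimethylsilyloxy)pent-2-enyl]oxiran-2-yl]-2-methylcyclohexan-6α-yl 3-methylbutanoate (both C8 epimers) | CC(C)CC(=O)O[C@@H]1[C@@H](O[Si](C)(C)C(C)(C)C)[C@@]2(C)O[C@H]2C[C@H]1[C@]1(C(O)/C=C/C(C)(C)O[Si](C)(C)C)CO1 | intermediate
23 | 5β-[(2R)-2-[(E)-1,4-dihydroxy-4-methylpent-2-enyl]oxiran-2-yl]-2β,3β-epoxy-1β-hydroxy-2-methylcyclohexan-6α-yl 3-methylbutanoate (both C8 epimers) | CC(C)CC(=O)O[C@@H]1[C@@H](O)[C@@]2(C)O[C@H]2C[C@H]1[C@]1(C(O)/C=C/C(C)(C)O)CO1 | intermediate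
24 | CNP0292003.1 | CC(C)CC(=O)O[C@@H]1C(=O)[C@@]2(C)O[C@H]2C[C@H]1[C@]1(C(=O)/C=C/C(C)(C)O)CO1 | target

**Step count**

Total: 16 steps. Longest linear sequence: 14 steps (steps 1–2 or steps 3–4, then steps 5–16).

**Steps most likely to fail**

1. Step 5 (the step proposed as new). The C–C bond must form between a fully substituted donor carbon and a β-carbon next to the quaternary ketal carbon, so the Michael addition may be too slow and self-condensation of the enal or acylation of the amine by the activated ester may take over. In the acid stage, loss of the dioxolane would open a path to β-elimination of isovalerate and aromatisation. The fallback uses known chemistry and sets out from 4 and 5. The same amine catalyst adds the unsubstituted keto ester 5 to 4 to give tert-butyl (3R)-3-(2-methyl-1,3-dioxolan-2-yl)-5-oxo-2-propanoylpentanoate F1, which is not isolated. TsOH in toluene at 80 °C converts it to (5R)-2-methyl-5-(2-methyl-1,3-dioxolan-2-yl)cyclohex-2-en-1-one F2. Kinetic deprotonation at C6 with LiN(iPr)2 in THF at −78 °C and oxidation of the enolate with 2-(phenylsulfonyl)-3-phenyloxaziridine, anti to the C5 substituent, should give (5R,6S)-6-hydroxy-2-methyl-5-(2-methyl-1,3-dioxolan-2-yl)cyclohex-2-en-1-one F3. Acylation with 3-methylbutanoic anhydride and DMAP in pyridine returns to 10.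

2. Step 10. Deprotonation may occur in part at C5, followed by expulsion of the C6 isovalerate, or the methyl enolate may attack the neighbouring ester carbonyl before it is triflated. The fallback sets out from 14 and avoids enolate chemistry. Methylenation of the ketone with Zn, CH2Br2 and TiCl4 in CH2Cl2 gives 1β-(tert-butyldimethylsilyloxy)-2β,3β-epoxy-2-methyl-5β-(prop-1-en-2-yl)cyclohexan-6α-yl 3-methylbutanoate F4. Allylic hydroxylation of its methyl group with catalytic SeO2 and t-BuOOH in CH2Cl2 returns to 16.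

3. Step 12. The C5 stereocentre next to the alkene may oppose the tartrate (mismatched pair) and lower the facial selectivity, and the 2,2-disubstituted epoxy alcohol may be opened by isopropoxide on titanium. The fallback sets out from 16. Oxidation with MnO2 in CH2Cl2 gives 1β-(tert-butyldimethylsilyloxy)-2β,3β-epoxy-5β-(3-oxoprop-1-en-2-yl)-2-methylcyclohexan-6α-yl 3-methylbutanoate F5. Amine-catalysed epoxidation of this 2-substituted acrolein with aqueous H2O2 and a diphenylprolinol trimethylsilyl ether, using the catalyst enantiomer that delivers oxygen to the required face, comes back to the route at 18 and bypasses 17.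

**Further compounds**

F1 | step 5 | tert-butyl (3R)-3-(2-methyl-1,3-dioxolan-2-yl)-5-oxo-2-propanoylpentanoate | CCC(=O)C(C(=O)OC(C)(C)C)[C@@H](CC=O)C1(C)OCCO1
F2 | step 5 | (5R)-2-methyl-5-(2-methyl-1,3-dioxolan-2-yl)cyclohex-2-en-1-one | C1C(=O)C(C)=CC[C@H]1C1(C)OCCO1
F3 | step 5 | (5R,6S)-6-hydroxy-2-methyl-5-(2-methyl-1,3-dioxolan-2-yl)cyclohex-2-en-1-one | O[C@@H]1C(=O)C(C)=CC[C@H]1C1(C)OCCO1
F4 | step 10 | 1β-(tert-butyldimethylsilyloxy)-2β,3β-epoxy-2-methyl-5β-(prop-1-en-2-yl)cyclohexan-6α-yl 3-methylbutanoate | CC(C)CC(=O)O[C@@H]1[C@@H](O[Si](C)(C)C(C)(C)C)[C@@]2(C)O[C@H]2C[C@H]1C(C)=C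
F5 | step 12 | 1β-(tert-butyldimethylsilyloxy)-2β,3β-epoxy-5β-(3-oxoprop-1-en-2-yl)-2-methylcyclohexan-6α-yl 3-methylbutanoate | CC(C)CC(=O)O[C@@H]1[C@@H](O[Si](C)(C)C(C)(C)C)[C@@]2(C)O[C@H]2C[C@H]1C(=C)C=O
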